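At early times the Z readings of both runs stood too close to the charge, against a scatter of 0.5 percentage points, to show a pace I could trust, so I took the last two, at 8.00 h and 12.0 h.

the same everywhere: X 1.4 mM
- Sunday's: Z 0.67 M; L 2 mM; run made earlier
- Wednesday's: Z 1.5 M; L 2 mM; run made earlier
- flask: Z 1.0 M; L 2.0 mM; time 20 h

| run | time / h | G / % | Z / % |
|---|---|---|---|
| Sunday's | 1.00 | 0.1 | 100.6 |
| Sunday's | 1.50 | 0.3 | 99.7 |
| Sunday's | 2.50 | 0.3 | 100.1 |
| Sunday's | 4.00 | 0.6 | 99.8 |
| Sunday's | 8.00 | 0.9 | 98.6 |
| Sunday's | 12.0 | 2.6 | 97.4 |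
| Wednesday's | 1.00 | 0.8 | 99.3 |
| Wednesday's | 1.50 | 1.0 | 99.2 |
| Wednesday's | 2.50 | 0 | 99.1 |
| Wednesday's | 4.00 | 0.9 | 98.5 |
| Wednesday's | 8.00 | 2.2 | 97.4 |
| Wednesday's | 12.0 | 4.6 | 94.8 |

(each reading ± 0.5 percentage points)

- the average divides the monomer in chains by the number of chains begun, living and dead together
- the earlier runs do not show the number of chains; that part of a forecast is a guess

1. average number of monomer units in a chain (chains begun, living or dead) at 20 h
2. part of the Z that has reacted at 20 h

Between those two times I took the fraction of Z lost per hour as a logarithm of the Z left, averaged it over both runs, and called it the late pace, 0.00491 h⁻¹, a pseudo-first-order constant read with that scatter. The two runs left a mean of 96.1 % of their Z at 12.0 h, so running this pace on to 20 h gave me 7.60 % reacted in the flask. But the runs do not show the number of chains, so I had no reckoning for the average length.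

The forecast put c at 9 % (6 % to 14 %), above my figure, and dp at 80 (35 to 400), adding “The number of chains is a guess”.

The flask gave c of 6.43 % and dp of 221.

    Z + L → Q + G (k = 7.90 × 10⁻⁴ M⁻¹ min⁻¹)
    Z + Q → G + Q, rate k2*[Q]*[Z] (k = 0.250 M⁻¹ min⁻¹)
    L + X → E (k = 9.40 M⁻¹ min⁻¹)
    Z + L → J (k = 8.30 × 10⁻⁴ M⁻¹ min⁻¹)

At 11.9 h in the flask, growth used Z 610 times as fast as chain starting, and Q stood at 2.89 × 10⁻⁴ M at 20.0 h, less than the L charged. At 20.0 h in the flask the half-life of Z by growth, taken at that moment's rate, was 160 h, which is 0.00433 h⁻¹.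

For the same flask read at 30 h, my pace carried on from 6.43 % gave 10.9 %; the computed result was 10.5 %.

The runs come from a simulation with made-up constants; the scatter is artificial.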